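**Retrosynthetic overview** (lignan numbering: syringyl arm C7–C9, guaiacyl arm C7′–C9′)
1. C7–OH ⇐ aryl ketone 11 by reagent-controlled hydride delivery (C7 S); the C7–aryl bond ⇐ aldehyde 6 + syringyl-lithium 9.
2. Tetrahydrofuran ring (O, C9, C8, C8′, C9′) ⇐ ring contraction of the seven-membered vinyl acetal 5 (4,5-dihydro-1,3-dioxepin → tetrahydrofuran-3-carbaldehyde): the acetal CH2 leaves the enol oxygen and bonds to C8 (it becomes C9), the enol-ether CH becomes the C7 aldehyde, and C8 is set trans to C8′.
3. Feature used: C9 and C9′ are bare O–CH2 groups and C8 carries the oxygenated exocyclic C7, so the O–CH2–C8–C7(–O) array of the ring is the retron of a vinyl formaldehyde acetal.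
4. 5 ⇐ enantioselective benzyl Heck reaction of commercial 4,7-dihydro-1,3-dioxepin 4 (it supplies C7, C8, C8′, C9, C9′ and both oxygens) with the vanillyl trifluoroacetate 3; this sets C8′.
5. Ring order: the dioxepin ring is bought; the only ring made is the tetrahydrofuran, in step 4.

Key step: step 4

Assumption: the sense of induction of the phosphoramidite in step 3 is not predicted here; the ligand antipode that gives the (5R) enol ether 5 is the one used.

Step 1
Reactants: 1 vanillyl alcohol [4-(hydroxymethyl)-2-methoxyphenol]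
Product: 2 4-(hydroxymethyl)-2-methoxyphenyl pivalate
Conditions: PivCl (1.05 equiv), NaOH (1.05 equiv), H2O/CH2Cl2, Bu4NBr (cat.), 0 °C
Reagents that add atoms: pivaloyl chloride, CC(C)(C)C(=O)Cl
Why: Schotten–Baumann O-acylation: aqueous NaOH deprotonates only the phenol (pKa about 10), so the phenoxide is acylated while the benzylic alcohol stays free, and the electron-poor pivalate later keeps the benzylic ester from ionising to a quinone methide.

Step 2
Reactants: 2 4-(hydroxymethyl)-2-methoxyphenyl pivalate
Product: 3 2-methoxy-4-{[(trifluoroacetyl)oxy]methyl}phenyl pivalate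
Conditions: (CF3CO)2O (1.2 equiv), pyridine (1.5 equiv), CH2Cl2, 0 °C
Reagents that add atoms: trifluoroacetic anhydride, FC(F)(F)C(=O)OC(=O)C(F)(F)F
Why: Acylation of the primary benzylic alcohol with trifluoroacetic anhydride should give the benzylic trifluoroacetate, the leaving-group class used for oxidative addition in palladium-catalysed benzyl Heck reactions.

Step 3
Reactants: 3 2-methoxy-4-{[(trifluoroacetyl)oxy]methyl}phenyl pivalate, 4 4,7-dihydro-1,3-dioxepin
Product: 5 4-{[(5R)-4,5-dihydro-1,3-dioxepin-5-yl]methyl}-2-methoxyphenyl pivalate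
Conditions: 4 (4 equiv), Pd(dba)2 (5 mol %), BINOL-derived phosphoramidite L* (6 mol %), Li2CO3 (1.5 equiv), 1,4-dioxane, 60 °C
Reagents that add atoms: none
Why: Asymmetric Mizoroki–Heck reaction of a benzylic electrophile with a cyclic olefin: oxidative addition gives a cationic η3-benzylpalladium species, ligand-controlled syn-carbopalladation of one of the two enantiotopic olefin carbons of the Cs-symmetric dioxepin sets C5 (lignan C8′, R), and syn β-hydride elimination can only occur toward C7 (the C5–H is anti to Pd), which gives the enol ether without touching the new stereocentre.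

Step 4
Reactants: 5 4-{[(5R)-4,5-dihydro-1,3-dioxepin-5-yl]methyl}-2-methoxyphenyl pivalate
Product: 6 4-{[(3R,4R)-4-formyltetrahydrofuran-3-yl]methyl}-2-methoxyphenyl pivalate (trans)
Conditions: TMSOTf (10 mol %), 2,6-di-tert-butyl-4-methylpyridine (10 mol %), CH2Cl2 (0.02 M), −78 → −30 °C; Et3N quench
Reagents that add atoms: none
Why: This is the Lewis-acid-catalysed vinyl acetal rearrangement (formal 1,3-O→C shift, Petasis–Ferrier type) known for 4,5-dihydro-1,3-dioxepins, which contract to tetrahydrofuran-3-carbaldehydes: TMSOTf silylates the enol oxygen O1, the C2–O1 bond ionises to a (Z)-silyl enol ether tethered to the alkoxymethyl oxocarbenium CH2=O3+, and the enol carbon C6 attacks C2 in an intramolecular Mukaiyama-type step that releases the silyl cation for the next turnover, so 5 and 6 are isomers. The seven-membered acetal thereby contracts to the tetrahydrofuran (O3, C2, C6, C5, C4 = ring O, C9, C8, C8′, C9′) by a 5-(enolexo)-endo-trig closure onto the oxocarbenium, formally disfavoured but routine for an oxocarbenium and an enol held by a three-atom tether. The new stereocentre C3 (lignan C8) is controlled by the existing C8′ centre: in the (Z)-enol ether A(1,3) strain places the C8′–H in the enol plane, the tethered oxocarbenium reaches the face opposite to the benzyl group, and formyl and benzyl should end up trans (3R,4R). The trans isomer is also the thermodynamic one at this epimerisable α-formyl centre, while C8′ cannot epimerise. The step needs C- over O-recombination and ionisation of C2–O1 and not of C2–O3: C–C bond formation is irreversible, the enol oxygen is the better leaving group, high dilution disfavours intermolecular aldol-type reaction of 6 with 5, and the pivaloyloxy arene is too electron-poor and too remote for Friedel–Crafts capture.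

Step 5
Reactants: 7 4-bromo-2,6-dimethoxyphenol
Product: 8 (4-bromo-2,6-dimethoxyphenoxy)(tert-butyl)dimethylsilane
Conditions: TBSCl (1.2 equiv), imidazole (2.5 equiv), DMF, rt
Reagents that add atoms: tert-butyldimethylsilyl chloride, CC(C)(C)[Si](C)(C)Cl
Why: Imidazole-promoted silylation of the hindered phenol should give a bromide that tolerates bromine–lithium exchange and whose silyl ether falls off under the final basic methanolysis.

Step 6
Reactants: 8 (4-bromo-2,6-dimethoxyphenoxy)(tert-butyl)dimethylsilane, 6 4-{[(3R,4R)-4-formyltetrahydrofuran-3-yl]methyl}-2-methoxyphenyl pivalate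
Product: 10 4-{[(3R,4R)-4-{[4-(tert-butyldimethylsilyloxy)-3,5-dimethoxyphenyl](hydroxy)methyl}tetrahydrofuran-3-yl]methyl}-2-methoxyphenyl pivalate (both C7 epimers), via aryllithium 9 (not isolated)
Conditions: 8 (1.15 equiv), n-BuLi (1.1 equiv), THF, −78 °C, 30 min; then 6, −78 °C; H2O quench
Reagents that add atoms: n-butyllithium, [Li]CCCC (supplies the lithium of 9 only; nothing from it remains in 10)
Why: Bromine–lithium exchange followed by 1,2-addition of the aryllithium to the aldehyde, which at −78 °C is far more electrophilic than the hindered aryl pivalate; the C7 epimer ratio does not matter (Felkin–Anh addition would favour 7R) because C7 is oxidised in step 7.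

Step 7
Reactants: 10 4-{[(3R,4R)-4-{[4-(tert-butyldimethylsilyloxy)-3,5-dimethoxyphenyl](hydroxy)methyl}tetrahydrofuran-3-yl]methyl}-2-methoxyphenyl pivalate
Product: 11 4-{[(3R,4R)-4-[4-(tert-butyldimethylsilyloxy)-3,5-dimethoxybenzoyl]tetrahydrofuran-3-yl]methyl}-2-methoxyphenyl pivalate
Conditions: Dess–Martin periodinane (1.3 equiv), CH2Cl2, 0 °C → rt
Reagents that add atoms: none
Why: Dess–Martin oxidation of the secondary benzylic alcohol to the aryl ketone under near-neutral conditions that leave the silyl ether and the pivalate intact; C8 stays in its thermodynamic trans configuration (a residual cis isomer could be converged at this stage with DBU).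

Step 8
Reactants: 11 4-{[(3R,4R)-4-[4-(tert-butyldimethylsilyloxy)-3,5-dimethoxybenzoyl]tetrahydrofuran-3-yl]methyl}-2-methoxyphenyl pivalate
Product: 12 4-{[(3R,4R)-4-{(S)-[4-(tert-butyldimethylsilyloxy)-3,5-dimethoxyphenyl](hydroxy)methyl}tetrahydrofuran-3-yl]methyl}-2-methoxyphenyl pivalate
Conditions: 2-methyl-CBS-oxazaborolidine (20 mol %, the enantiomer that delivers 12), BH3·SMe2 (1.0 equiv), THF, −20 °C; MeOH quench
Reagents that add atoms: none
Why: Corey–Bakshi–Shibata reduction: with the aryl group as the large substituent the chosen oxazaborolidine enantiomer directs hydride to the face that gives the (S)-carbinol, and this is expected to be matched with the Felkin–Anh preference of the (3R) α-centre (branched C8′ anti to the hydride), so C7 should be set as S; borane leaves the aryl pivalate untouched at −20 °C.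

Step 9
Reactants: 12 4-{[(3R,4R)-4-{(S)-[4-(tert-butyldimethylsilyloxy)-3,5-dimethoxyphenyl](hydroxy)methyl}tetrahydrofuran-3-yl]methyl}-2-methoxyphenyl pivalate
Product: 13 4-[(S)-hydroxy{(3R,4R)-4-[(4-hydroxy-3-methoxyphenyl)methyl]tetrahydrofuran-3-yl}methyl]-2,6-dimethoxyphenol (CNP0307127.1)
Conditions: NaOMe (0.3 equiv), MeOH, rt; AcOH (0.3 equiv) on work-up
Reagents that add atoms: none
Why: Methoxide-catalysed methanolysis (transesterification of the aryl pivalate and Si–O cleavage of the phenolic silyl ether) should free both phenols at room temperature, where the 4-hydroxybenzylic carbinol does not yet form a quinone methide, and touches no stereocentre.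

**Compound list**
1 | vanillyl alcohol, 4-(hydroxymethyl)-2-methoxyphenol | COc1cc(CO)ccc1O | starting material
2 | 4-(hydroxymethyl)-2-methoxyphenyl pivalate | COc1cc(CO)ccc1OC(=O)C(C)(C)C | intermediate
3 | 2-methoxy-4-{[(trifluoroacetyl)oxy]methyl}phenyl pivalate | COc1cc(COC(=O)C(F)(F)F)ccc1OC(=O)C(C)(C)C | intermediate
4 | 4,7-dihydro-1,3-dioxepin | C1OCC=CCO1 | starting material
5 | 4-{[(5R)-4,5-dihydro-1,3-dioxepin-5-yl]methyl}-2-methoxyphenyl pivalate | COc1cc(C[C@H]2COCOC=C2)ccc1OC(=O)C(C)(C)C | intermediate
6 | 4-{[(3R,4R)-4-formyltetrahydrofuran-3-yl]methyl}-2-methoxyphenyl pivalate (trans) | COc1cc(C[C@H]2COC[C@@H]2C=O)ccc1OC(=O)C(C)(C)C | intermediate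
7 | 4-bromo-2,6-dimethoxyphenol | COc1cc(Br)cc(OC)c1O | starting material
8 | (4-bromo-2,6-dimethoxyphenoxy)(tert-butyl)dimethylsilane | COc1cc(Br)cc(OC)c1O[Si](C)(C)C(C)(C)C | intermediate
9 | {4-[(tert-butyldimethylsilyl)oxy]-3,5-dimethoxyphenyl}lithium | [Li]c1cc(OC)c(O[Si](C)(C)C(C)(C)C)c(OC)c1 | intermediate
10 | 4-{[(3R,4R)-4-{[4-(tert-butyldimethylsilyloxy)-3,5-dimethoxyphenyl](hydroxy)methyl}tetrahydrofuran-3-yl]methyl}-2-methoxyphenyl pivalate, both C7 epimers | COc1cc(C[C@H]2COC[C@@H]2C(O)c2cc(OC)c(O[Si](C)(C)C(C)(C)C)c(OC)c2)ccc1OC(=O)C(C)(C)C | intermediate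
11 | 4-{[(3R,4R)-4-[4-(tert-butyldimethylsilyloxy)-3,5-dimethoxybenzoyl]tetrahydrofuran-3-yl]methyl}-2-methoxyphenyl pivalate | COc1cc(C[C@H]2COC[C@@H]2C(=O)c2cc(OC)c(O[Si](C)(C)C(C)(C)C)c(OC)c2)ccc1OC(=O)C(C)(C)C | intermediate
12 | 4-{[(3R,4R)-4-{(S)-[4-(tert-butyldimethylsilyloxy)-3,5-dimethoxyphenyl](hydroxy)methyl}tetrahydrofuran-3-yl]methyl}-2-methoxyphenyl pivalate | COc1cc(C[C@H]2COC[C@@H]2[C@H](O)c2cc(OC)c(O[Si](C)(C)C(C)(C)C)c(OC)c2)ccc1OC(=O)C(C)(C)C | intermediate
13 | 4-[(S)-hydroxy{(3R,4R)-4-[(4-hydroxy-3-methoxyphenyl)methyl]tetrahydrofuran-3-yl}methyl]-2,6-dimethoxyphenol | COc1cc(C[C@H]2COC[C@@H]2[C@H](O)c2cc(OC)c(O)c(OC)c2)ccc1O | target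

**Totals**
Total step count: 9. Longest linear sequence: 8 steps (1 → 2 → 3 → 5 → 6 → 10 → 11 → 12 → 13, that is steps 1–4 and 6–9).

**Steps most likely to fail**

Step 3. The η3-benzylpalladium species may insert the hindered cis-disubstituted seven-membered olefin slowly or with poor discrimination between the enantiotopic olefin carbons, so that the enantiomeric purity of C8′ is lost at its source, or the benzyl fragment is consumed by homocoupling. The fallback sets out from 2 and comes back at 6; it takes C8′ from an auxiliary instead of a catalyst. Appel bromination of 2 (CBr4, PPh3) should give 4-(bromomethyl)-2-methoxyphenyl pivalate F1. (R)-4-Benzyl-3-(pent-4-enoyl)oxazolidin-2-one F2 is made from commercial (R)-4-benzyl-2-oxazolidinone, n-BuLi and pent-4-enoyl chloride. Evans alkylation of its sodium enolate (NaHMDS, THF, −78 °C) with F1, on the enolate face opposite to the auxiliary benzyl group, should give (R)-4-benzyl-3-[(2S)-2-{[3-methoxy-4-(pivaloyloxy)phenyl]methyl}pent-4-enoyl]oxazolidin-2-one F3. Reductive removal of the auxiliary (NaBH4, THF/H2O) gives 4-[(2S)-2-(hydroxymethyl)pent-4-en-1-yl]-2-methoxyphenyl pivalate F4, and MOMCl/i-Pr2NEt gives 2-methoxy-4-{(2S)-2-[(methoxymethoxy)methyl]pent-4-en-1-yl}phenyl pivalate F5. Ozonolysis (O3, CH2Cl2, −78 °C; PPh3) gives 2-methoxy-4-{(2R)-2-[(methoxymethoxy)methyl]-4-oxobutyl}phenyl pivalate F6. TMSOTf/i-Pr2NEt at high dilution (one-pot enol silane formation and intramolecular Mukaiyama-type alkylation by the tethered MOM-derived oxocarbenium) should close F6 to 6.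

Step 4. Ionisation of the unsubstituted acetal carbon may be slow, so that adventitious protonation of the enol ether or intermolecular aldol-type oligomerisation outruns the intramolecular C–C bond formation. The fallback sets out from 5 and comes back at 6; it opens the acetal first and closes the ring in a separate, thiophile-triggered step. PhSSiMe3 with catalytic ZnI2/Bu4NI should exchange the enol oxygen at the acetal carbon for phenylthio and give the open-chain 2-methoxy-4-{(2R,3Z)-2-{[(phenylthio)methoxy]methyl}-4-[(trimethylsilyl)oxy]but-3-en-1-yl}phenyl pivalate F7. AgOTf (CH2Cl2, −40 °C, molecular sieves) then removes the thiolate, and the oxocarbenium, formed irreversibly under non-acidic conditions, is alkylated by the enol silane to give 6.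

Step 8. Facial selectivity of hydride delivery may be poor, because the oxazaborolidine differentiates an aryl from a branched alkyl group less well than from a methyl group, so that the 7R epimer forms alongside 12. The fallback sets out from 11 and comes back at 13; it corrects C7 by SN2 inversion instead of facial control. After reduction of 11, the 7R epimer 4-{[(3R,4R)-4-{(R)-[4-(tert-butyldimethylsilyloxy)-3,5-dimethoxyphenyl](hydroxy)methyl}tetrahydrofuran-3-yl]methyl}-2-methoxyphenyl pivalate F8 is separated from 12. Mitsunobu esterification of F8 (4-nitrobenzoic acid, PPh3, DIAD, toluene, −20 °C) should give with inversion the (7S) ester (S)-[4-(tert-butyldimethylsilyloxy)-3,5-dimethoxyphenyl]{(3R,4R)-4-{[3-methoxy-4-(pivaloyloxy)phenyl]methyl}tetrahydrofuran-3-yl}methyl 4-nitrobenzoate F9. Its nitrobenzoate is cleaved together with the pivalate and the silyl ether under the conditions of step 9 to give 13.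

**Further compounds**
F1 | step 3 | 4-(bromomethyl)-2-methoxyphenyl pivalate | COc1cc(CBr)ccc1OC(=O)C(C)(C)C
F2 | step 3 | (R)-4-benzyl-3-(pent-4-enoyl)oxazolidin-2-one | C=CCCC(=O)N1[C@H](Cc2ccccc2)COC1=O
F3 | step 3 | (R)-4-benzyl-3-[(2S)-2-{[3-methoxy-4-(pivaloyloxy)phenyl]methyl}pent-4-enoyl]oxazolidin-2-one | C=CC[C@@H](Cc1ccc(OC(=O)C(C)(C)C)c(OC)c1)C(=O)N1[C@H](Cc2ccccc2)COC1=O
F4 | step 3 | 4-[(2S)-2-(hydroxymethyl)pent-4-en-1-yl]-2-methoxyphenyl pivalate | C=CC[C@@H](Cc1ccc(OC(=O)C(C)(C)C)c(OC)c1)CO
F5 | step 3 | 2-methoxy-4-{(2S)-2-[(methoxymethoxy)methyl]pent-4-en-1-yl}phenyl pivalate | C=CC[C@@H](Cc1ccc(OC(=O)C(C)(C)C)c(OC)c1)COCOC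
F6 | step 3 | 2-methoxy-4-{(2R)-2-[(methoxymethoxy)methyl]-4-oxobutyl}phenyl pivalate | O=CC[C@@H](Cc1ccc(OC(=O)C(C)(C)C)c(OC)c1)COCOC
F7 | step 4 | 2-methoxy-4-{(2R,3Z)-2-{[(phenylthio)methoxy]methyl}-4-[(trimethylsilyl)oxy]but-3-en-1-yl}phenyl pivalate | C[Si](C)(C)O/C=C\[C@H](COCSc1ccccc1)Cc1ccc(OC(=O)C(C)(C)C)c(OC)c1
F8 | step 8 | 4-{[(3R,4R)-4-{(R)-[4-(tert-butyldimethylsilyloxy)-3,5-dimethoxyphenyl](hydroxy)methyl}tetrahydrofuran-3-yl]methyl}-2-methoxyphenyl pivalate | COc1cc(C[C@H]2COC[C@@H]2[C@@H](O)c2cc(OC)c(O[Si](C)(C)C(C)(C)C)c(OC)c2)ccc1OC(=O)C(C)(C)C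
F9 | step 8 | (S)-[4-(tert-butyldimethylsilyloxy)-3,5-dimethoxyphenyl]{(3R,4R)-4-{[3-methoxy-4-(pivaloyloxy)phenyl]methyl}tetrahydrofuran-3-yl}methyl 4-nitrobenzoate | COc1cc(C[C@H]2COC[C@@H]2[C@H](OC(=O)c2ccc(cc2)[N+](=O)[O-])c2cc(OC)c(O[Si](C)(C)C(C)(C)C)c(OC)c2)ccc1OC(=O)C(C)(C)C
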